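**Retrosynthetic overview**

- The target comes from tetrabenzyl ether 26 by hydrogenolysis; ring C of the flavonol is closed last, by Algar–Flynn–Oyamada oxidation of chalcone 23, itself from aldehyde 19 and ring-A ketone 21.
- Aldehyde 19 comes from diester 15 by reduction and cleavage of the side-chain alkene.
- Key bond C3–C3a of the dihydrobenzofuran: trivalent-iodine ring contraction of (2R)-chromanone 10. The ketone α-carbon, normally a nucleophile, is turned into an enolonium equivalent and captures the ipso carbon of its own benzo ring; the C2 stereocentre dictates trans C3.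
- Chromanone 10 comes from enantioselective conjugate arylation of chromone 8, which comes from ketone-directed C5–H olefination of chromone 6 (from 2',3'-dihydroxyacetophenone).
- Ring order: pyranone (chromone), then chiral chromanone, then ring-contracted dihydrofuran, then flavonol ring C.

Assumption: 1, 9 and 20 are taken as catalogue chemicals, and (S)-t-BuPyOx is taken to give the (2R)-chromanone as it gives (R)-ketones with cyclic enones (otherwise its antipode is used).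

**Route**

Step 1
Reactants: 1 2',3'-dihydroxyacetophenone; 2 benzyl bromide
Product: 3 1-[3-(benzyloxy)-2-hydroxyphenyl]ethan-1-one
Conditions: NaH (2.1 equiv), DMSO, rt; then BnBr (1.0 equiv), rt
Reagents that add atoms: benzyl bromide, BrCc1ccccc1
Why: Williamson etherification of the dianion, in which the 3-phenoxide is the more nucleophilic because the 2-phenoxide is chelated to the carbonyl group.

Step 2
Reactants: 3 1-[3-(benzyloxy)-2-hydroxyphenyl]ethan-1-one; 4 N,N-dimethylformamide dimethyl acetal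
Product: 6 8-(benzyloxy)-4H-chromen-4-one, via enaminone 5 (not isolated)
Conditions: DMF-DMA (3 equiv), toluene, 100 °C; evaporate; conc. HCl, CH2Cl2, rt
Reagents that add atoms: N,N-dimethylformamide dimethyl acetal, COC(OC)N(C)C
Why: Enaminone condensation followed by acid-induced addition–elimination of the phenol (standard chromone synthesis), which supplies C2 of the pyranone.

Step 3
Reactants: 6 8-(benzyloxy)-4H-chromen-4-one; 7 methyl acrylate
Product: 8 methyl (E)-3-[8-(benzyloxy)-4-oxo-4H-chromen-5-yl]prop-2-enoate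
Conditions: [Cp*RhCl2]2 (2.5 mol %), AgSbF6 (10 mol %), Cu(OAc)2 (2.1 equiv), ClCH2CH2Cl, 110 °C
Reagents that add atoms: methyl acrylate, C=CC(=O)OC
Why: Ketone-directed oxidative C–H olefination (Fujiwara–Moritani type, trivalent rhodium) at the peri position C5 through a five-membered rhodacycle, which installs the carbon that becomes C1' of the flavonol on the only C–H next to the carbonyl.

Step 4
Reactants: 8 methyl (E)-3-[8-(benzyloxy)-4-oxo-4H-chromen-5-yl]prop-2-enoate; 9 [4-(benzyloxy)-3-methoxyphenyl]boronic acid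
Product: 10 methyl (E)-3-[(2R)-8-(benzyloxy)-2-[4-(benzyloxy)-3-methoxyphenyl]-4-oxo-3,4-dihydro-2H-chromen-5-yl]prop-2-enoate
Conditions: Pd(OCOCF3)2 (5 mol %), (S)-t-BuPyOx (6 mol %), NH4PF6 (30 mol %), H2O (5 equiv), 9 (2 equiv), ClCH2CH2Cl, 60 °C
Reagents that add atoms: [4-(benzyloxy)-3-methoxyphenyl]boronic acid, COc1cc(B(O)O)ccc1OCc1ccccc1
Why: Enantioselective conjugate addition of an arylboronic acid to a chromone with a divalent palladium pyridine-oxazoline catalyst; the ligand-controlled face of aryl transfer sets C2 as R, and the acyclic cinnamate is a much poorer acceptor than the cyclic vinylogous ester.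

Step 5
Reactants: 10 methyl (E)-3-[(2R)-8-(benzyloxy)-2-[4-(benzyloxy)-3-methoxyphenyl]-4-oxo-3,4-dihydro-2H-chromen-5-yl]prop-2-enoate; 11 (diacetoxyiodo)benzene; 12 trimethyl orthoformate
Product: 15 methyl (2R,3R)-7-(benzyloxy)-2-[4-(benzyloxy)-3-methoxyphenyl]-4-[(E)-3-methoxy-3-oxoprop-1-en-1-yl]-2,3-dihydro-1-benzofuran-3-carboxylate, via 4-methoxy-2H-chromene enol ether 13 (not isolated), via 2,3-trans 3-iodanyl dimethyl ketal 14 (not isolated)
Conditions: PhI(OAc)2 (1.2 equiv), conc. H2SO4 (0.5 equiv), HC(OMe)3, rt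
Reagents that add atoms: trimethyl orthoformate, COC(OC)OC
Why: Oxidative ring contraction of a flavanone with trivalent iodine (Prakash-type 1,2-aryl shift): enol ether 13 is iodinated anti to the C2 aryl group to give 14, an enolonium equivalent, and the benzo-ring ipso carbon, pushed by the two ketal oxygens, migrates from C4 to the now electrophilic C3 with inversion, which places CO2Me trans to the untouched C2 aryl group, i.e. (2R,3R).

Step 6
Reactants: 15 methyl (2R,3R)-7-(benzyloxy)-2-[4-(benzyloxy)-3-methoxyphenyl]-4-[(E)-3-methoxy-3-oxoprop-1-en-1-yl]-2,3-dihydro-1-benzofuran-3-carboxylate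
Product: 16 [(2R,3S)-7-(benzyloxy)-2-[4-(benzyloxy)-3-methoxyphenyl]-4-[(E)-3-hydroxyprop-1-en-1-yl]-2,3-dihydro-1-benzofuran-3-yl]methanol
Conditions: i-Bu2AlH (6 equiv), CH2Cl2, −78 to 0 °C; aqueous potassium sodium tartrate
Reagents that add atoms: none
Why: Hydride reduction of both esters (1,2-reduction of the enoate) without touching a stereocentre; the C3 descriptor changes from R to S only because CO2Me becomes CH2OH.

Step 7
Reactants: 16 [(2R,3S)-7-(benzyloxy)-2-[4-(benzyloxy)-3-methoxyphenyl]-4-[(E)-3-hydroxyprop-1-en-1-yl]-2,3-dihydro-1-benzofuran-3-yl]methanol; 17 sodium periodate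
Product: 19 (2R,3S)-7-(benzyloxy)-2-[4-(benzyloxy)-3-methoxyphenyl]-3-(hydroxymethyl)-2,3-dihydro-1-benzofuran-4-carbaldehyde, via triol 18 (not isolated)
Conditions: OsO4 (2 mol %), NaIO4 (4 equiv), 2,6-lutidine (2 equiv), 1,4-dioxane/H2O 3:1, rt
Reagents that add atoms: osmium tetroxide, O=[Os](=O)(=O)=O (catalytic oxygen carrier); sodium periodate, [Na+].[O-]I(=O)(=O)=O (terminal oxygen source)
Why: Lemieux–Johnson dihydroxylation and glycol cleavage of the only alkene unmasks the aryl aldehyde, while the benzyl ethers, the electron-rich arenes and the primary alcohol are inert.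

Step 8
Reactants: 20 2',4',6'-trihydroxyacetophenone; 2 benzyl bromide
Product: 21 1-[2,4-bis(benzyloxy)-6-hydroxyphenyl]ethan-1-one
Conditions: BnBr (2.1 equiv), K2CO3 (2.2 equiv), DMF, rt
Reagents that add atoms: benzyl bromide, BrCc1ccccc1
Why: Williamson etherification that stops at the dibenzyl ether because the remaining ortho hydroxyl is hydrogen-bonded to the ketone.

Step 9
Reactants: 19 (2R,3S)-7-(benzyloxy)-2-[4-(benzyloxy)-3-methoxyphenyl]-3-(hydroxymethyl)-2,3-dihydro-1-benzofuran-4-carbaldehyde; 21 1-[2,4-bis(benzyloxy)-6-hydroxyphenyl]ethan-1-one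
Product: 23 (2E)-1-[2,4-bis(benzyloxy)-6-hydroxyphenyl]-3-[(2R,3S)-7-(benzyloxy)-2-[4-(benzyloxy)-3-methoxyphenyl]-3-(hydroxymethyl)-2,3-dihydro-1-benzofuran-4-yl]prop-2-en-1-one, via aldol adduct 22 (not isolated)
Conditions: 21 (1.2 equiv), 50% aq KOH, EtOH/THF, rt, 48 h
Reagents that add atoms: none
Why: Claisen–Schmidt condensation to the E-chalcone; the dihydrobenzofuran has no acidic C–H left, so both stereocentres are safe in base.

Step 10
Reactants: 23 (2E)-1-[2,4-bis(benzyloxy)-6-hydroxyphenyl]-3-[(2R,3S)-7-(benzyloxy)-2-[4-(benzyloxy)-3-methoxyphenyl]-3-(hydroxymethyl)-2,3-dihydro-1-benzofuran-4-yl]prop-2-en-1-one; 24 hydrogen peroxide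
Product: 26 5,7-bis(benzyloxy)-2-[(2R,3S)-7-(benzyloxy)-2-[4-(benzyloxy)-3-methoxyphenyl]-3-(hydroxymethyl)-2,3-dihydro-1-benzofuran-4-yl]-3-hydroxy-4H-chromen-4-one, via dihydroflavonol 25 (not isolated)
Conditions: 30% aq H2O2, 2 M NaOH, MeOH/THF, 0 °C to rt
Reagents that add atoms: hydrogen peroxide, OO
Why: Algar–Flynn–Oyamada reaction: oxa-Michael closure of the phenoxide with α-hydroxylation gives 25, which is oxidised on to the flavonol, so the two transient stereocentres disappear.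

Step 11
Reactants: 26 5,7-bis(benzyloxy)-2-[(2R,3S)-7-(benzyloxy)-2-[4-(benzyloxy)-3-methoxyphenyl]-3-(hydroxymethyl)-2,3-dihydro-1-benzofuran-4-yl]-3-hydroxy-4H-chromen-4-one
Product: 27 2-[(2R,3S)-7-hydroxy-2-(4-hydroxy-3-methoxyphenyl)-3-(hydroxymethyl)-2,3-dihydro-1-benzofuran-4-yl]-3,5,7-trihydroxy-4H-chromen-4-one (CNP0195987.1)
Conditions: H2 (1 atm), 10% Pd on carbon, THF/MeOH, rt, stopped after 4 equiv uptake
Reagents that add atoms: none
Why: Hydrogenolysis of the four benzyl aryl ethers, which are cleaved much faster than the cyclic benzylic C2–O bond or the flavonol double bond, so the methyl ether and both stereocentres survive.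

**Compound list**

1 | 2',3'-dihydroxyacetophenone | CC(=O)c1cccc(O)c1O | starting material
2 | benzyl bromide | BrCc1ccccc1 | starting material
3 | 1-[3-(benzyloxy)-2-hydroxyphenyl]ethan-1-one | CC(=O)c1cccc(OCc2ccccc2)c1O | intermediate
4 | N,N-dimethylformamide dimethyl acetal | COC(OC)N(C)C | starting material
5 | (E)-1-[3-(benzyloxy)-2-hydroxyphenyl]-3-(dimethylamino)prop-2-en-1-one | CN(C)/C=C/C(=O)c1cccc(OCc2ccccc2)c1O | intermediate
6 | 8-(benzyloxy)-4H-chromen-4-one | O=c1ccoc2c(OCc3ccccc3)cccc12 | intermediate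
7 | methyl acrylate | C=CC(=O)OC | starting material
8 | methyl (E)-3-[8-(benzyloxy)-4-oxo-4H-chromen-5-yl]prop-2-enoate | COC(=O)/C=C/c1ccc(OCc2ccccc2)c2occc(=O)c12 | intermediate
9 | [4-(benzyloxy)-3-methoxyphenyl]boronic acid | COc1cc(B(O)O)ccc1OCc1ccccc1 | starting material
10 | methyl (E)-3-[(2R)-8-(benzyloxy)-2-[4-(benzyloxy)-3-methoxyphenyl]-4-oxo-3,4-dihydro-2H-chromen-5-yl]prop-2-enoate | COc1cc([C@@H]2Oc3c(OCc4ccccc4)ccc(/C=C/C(=O)OC)c3C(=O)C2)ccc1OCc1ccccc1 | intermediate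
11 | (diacetoxyiodo)benzene, PhI(OAc)2 | CC(=O)OI(OC(C)=O)c1ccccc1 | starting material
12 | trimethyl orthoformate | COC(OC)OC | starting material
13 | methyl (E)-3-[(2R)-8-(benzyloxy)-2-[4-(benzyloxy)-3-methoxyphenyl]-4-methoxy-2H-chromen-5-yl]prop-2-enoate | COc1cc([C@@H]2Oc3c(OCc4ccccc4)ccc(/C=C/C(=O)OC)c3C(OC)=C2)ccc1OCc1ccccc1 | intermediate
14 | methyl (E)-3-[(2S,3S)-3-[acetoxy(phenyl)-λ3-iodanyl]-8-(benzyloxy)-2-[4-(benzyloxy)-3-methoxyphenyl]-4,4-dimethoxy-3,4-dihydro-2H-chromen-5-yl]prop-2-enoate (2,3-trans; same geometry at C2 as in 10) | COc1cc([C@@H]2Oc3c(OCc4ccccc4)ccc(/C=C/C(=O)OC)c3C(OC)(OC)[C@H]2I(OC(C)=O)c2ccccc2)ccc1OCc1ccccc1 | intermediate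
15 | methyl (2R,3R)-7-(benzyloxy)-2-[4-(benzyloxy)-3-methoxyphenyl]-4-[(E)-3-methoxy-3-oxoprop-1-en-1-yl]-2,3-dihydro-1-benzofuran-3-carboxylate | COc1cc([C@@H]2Oc3c(OCc4ccccc4)ccc(/C=C/C(=O)OC)c3[C@H]2C(=O)OC)ccc1OCc1ccccc1 | intermediate
16 | [(2R,3S)-7-(benzyloxy)-2-[4-(benzyloxy)-3-methoxyphenyl]-4-[(E)-3-hydroxyprop-1-en-1-yl]-2,3-dihydro-1-benzofuran-3-yl]methanol | COc1cc([C@@H]2Oc3c(OCc4ccccc4)ccc(/C=C/CO)c3[C@H]2CO)ccc1OCc1ccccc1 | intermediate
17 | sodium periodate | [Na+].[O-]I(=O)(=O)=O | starting material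
18 | 1-[(2R,3S)-7-(benzyloxy)-2-[4-(benzyloxy)-3-methoxyphenyl]-3-(hydroxymethyl)-2,3-dihydro-1-benzofuran-4-yl]propane-1,2,3-triol (mixture of the two syn-diol epimers) | COc1cc([C@@H]2Oc3c(OCc4ccccc4)ccc(C(O)C(O)CO)c3[C@H]2CO)ccc1OCc1ccccc1 | intermediate
19 | (2R,3S)-7-(benzyloxy)-2-[4-(benzyloxy)-3-methoxyphenyl]-3-(hydroxymethyl)-2,3-dihydro-1-benzofuran-4-carbaldehyde | COc1cc([C@@H]2Oc3c(OCc4ccccc4)ccc(C=O)c3[C@H]2CO)ccc1OCc1ccccc1 | intermediate
20 | 2',4',6'-trihydroxyacetophenone | CC(=O)c1c(O)cc(O)cc1O | starting material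
21 | 1-[2,4-bis(benzyloxy)-6-hydroxyphenyl]ethan-1-one | CC(=O)c1c(O)cc(OCc2ccccc2)cc1OCc1ccccc1 | intermediate
22 | 1-[2,4-bis(benzyloxy)-6-hydroxyphenyl]-3-[(2R,3S)-7-(benzyloxy)-2-[4-(benzyloxy)-3-methoxyphenyl]-3-(hydroxymethyl)-2,3-dihydro-1-benzofuran-4-yl]-3-hydroxypropan-1-one (carbinol epimers) | COc1cc([C@@H]2Oc3c(OCc4ccccc4)ccc(C(O)CC(=O)c4c(O)cc(OCc5ccccc5)cc4OCc4ccccc4)c3[C@H]2CO)ccc1OCc1ccccc1 | intermediate
23 | (2E)-1-[2,4-bis(benzyloxy)-6-hydroxyphenyl]-3-[(2R,3S)-7-(benzyloxy)-2-[4-(benzyloxy)-3-methoxyphenyl]-3-(hydroxymethyl)-2,3-dihydro-1-benzofuran-4-yl]prop-2-en-1-one | COc1cc([C@@H]2Oc3c(OCc4ccccc4)ccc(/C=C/C(=O)c4c(O)cc(OCc5ccccc5)cc4OCc4ccccc4)c3[C@H]2CO)ccc1OCc1ccccc1 | intermediate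
24 | hydrogen peroxide | OO | starting material
25 | 5,7-bis(benzyloxy)-2-[(2R,3S)-7-(benzyloxy)-2-[4-(benzyloxy)-3-methoxyphenyl]-3-(hydroxymethyl)-2,3-dihydro-1-benzofuran-4-yl]-3-hydroxy-2,3-dihydro-4H-chromen-4-one (epimers at the new ring) | COc1cc([C@@H]2Oc3c(OCc4ccccc4)ccc(C4Oc5cc(OCc6ccccc6)cc(OCc6ccccc6)c5C(=O)C4O)c3[C@H]2CO)ccc1OCc1ccccc1 | intermediate
26 | 5,7-bis(benzyloxy)-2-[(2R,3S)-7-(benzyloxy)-2-[4-(benzyloxy)-3-methoxyphenyl]-3-(hydroxymethyl)-2,3-dihydro-1-benzofuran-4-yl]-3-hydroxy-4H-chromen-4-one | COc1cc([C@@H]2Oc3c(OCc4ccccc4)ccc(-c4oc5cc(OCc6ccccc6)cc(OCc6ccccc6)c5c(=O)c4O)c3[C@H]2CO)ccc1OCc1ccccc1 | intermediate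
27 | 2-[(2R,3S)-7-hydroxy-2-(4-hydroxy-3-methoxyphenyl)-3-(hydroxymethyl)-2,3-dihydro-1-benzofuran-4-yl]-3,5,7-trihydroxy-4H-chromen-4-one | COc1cc([C@@H]2Oc3c(O)ccc(-c4oc5cc(O)cc(O)c5c(=O)c4O)c3[C@H]2CO)ccc1O | target

**Step count**

Total: 11 steps. Longest linear sequence: 10 steps (steps 1–7, then 9–11); step 8 is a one-step side branch.

**Steps most likely to fail, with fallbacks**

Step 5 (ring contraction). The migrating ring carries an ortho acrylate, which lowers its migratory aptitude and crowds the ipso carbon, so 2,3-shift of the electron-rich C2 aryl group (isoflavone) or simple 3-methoxylation may compete. The fallback sets out from chromone 6 and comes back at aldehyde 19. 6 is arylated with 9 under the Pd(OCOCF3)2/(S)-t-BuPyOx conditions to give (2R)-8-(benzyloxy)-2-[4-(benzyloxy)-3-methoxyphenyl]-2,3-dihydro-4H-chromen-4-one F1. The same PhI(OAc)2/HC(OMe)3/H2SO4 ring contraction, now on an unencumbered migrating ring, gives methyl (2R,3R)-7-(benzyloxy)-2-[4-(benzyloxy)-3-methoxyphenyl]-2,3-dihydro-1-benzofuran-3-carboxylate F2. Me3SnOH (ClCH2CH2Cl, 80 °C) gives the carboxylic acid F3. Carboxylate-directed C4–H olefination with methyl acrylate (Pd(OAc)2, Ac-Ile-OH, KHCO3, O2, t-AmOH, 85 °C) gives the 4-alkenyl acid F4. BH3·SMe2 reduces only the acid, giving the hydroxymethyl cinnamate F5, and OsO4/NaIO4 cleavage of F5 gives 19.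

Step 4 (asymmetric conjugate arylation). The C5 acrylate next to the carbonyl may slow the addition, compete as an acceptor or erode the enantioselectivity. The fallback sets out from 8 and comes back at 10. Racemic conjugate arylation of 8 with 9 (Pd(OCOCF3)2, 2,2'-bipyridine, aqueous AcOH/THF, 60 °C) gives the racemic flavanone F6. Kinetic resolution by asymmetric transfer hydrogenation (Cp*RhCl[(S,S)-TsDPEN] or its antipode, whichever reduces the (2S) ketone faster; HCO2H/Et3N) converts the unwanted enantiomer into the cis-flavan-4-ol F7 and leaves (2R)-10, which is separated by chromatography.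

Step 10 (Algar–Flynn–Oyamada). Chalcones with a substituent at the second ortho position of ring A (here benzyloxy) can give aurones instead of flavonols. The fallback sets out from chalcone 23 and comes back at 26. I2 (cat.) in DMSO at 120 °C closes ring C without oxygenation to give the flavone F8. Dimethyldioxirane (acetone/CH2Cl2, 0 °C) gives the flavone 2,3-epoxide F9, which TsOH isomerises to the 3-hydroxyflavone 26.

**Further compounds**

F1 | step 5 | (2R)-8-(benzyloxy)-2-[4-(benzyloxy)-3-methoxyphenyl]-2,3-dihydro-4H-chromen-4-one | COc1cc([C@@H]2Oc3c(OCc4ccccc4)cccc3C(=O)C2)ccc1OCc1ccccc1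
F2 | step 5 | methyl (2R,3R)-7-(benzyloxy)-2-[4-(benzyloxy)-3-methoxyphenyl]-2,3-dihydro-1-benzofuran-3-carboxylate | COc1cc([C@@H]2Oc3c(OCc4ccccc4)cccc3[C@H]2C(=O)OC)ccc1OCc1ccccc1
F3 | step 5 | (2R,3R)-7-(benzyloxy)-2-[4-(benzyloxy)-3-methoxyphenyl]-2,3-dihydro-1-benzofuran-3-carboxylic acid | COc1cc([C@@H]2Oc3c(OCc4ccccc4)cccc3[C@H]2C(=O)O)ccc1OCc1ccccc1
F4 | step 5 | (2R,3R)-7-(benzyloxy)-2-[4-(benzyloxy)-3-methoxyphenyl]-4-[(E)-3-methoxy-3-oxoprop-1-en-1-yl]-2,3-dihydro-1-benzofuran-3-carboxylic acid | COc1cc([C@@H]2Oc3c(OCc4ccccc4)ccc(/C=C/C(=O)OC)c3[C@H]2C(=O)O)ccc1OCc1ccccc1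
F5 | step 5 | methyl (E)-3-[(2R,3S)-7-(benzyloxy)-2-[4-(benzyloxy)-3-methoxyphenyl]-3-(hydroxymethyl)-2,3-dihydro-1-benzofuran-4-yl]prop-2-enoate | COc1cc([C@@H]2Oc3c(OCc4ccccc4)ccc(/C=C/C(=O)OC)c3[C@H]2CO)ccc1OCc1ccccc1
F6 | step 4 | racemic methyl (E)-3-[8-(benzyloxy)-2-[4-(benzyloxy)-3-methoxyphenyl]-4-oxo-3,4-dihydro-2H-chromen-5-yl]prop-2-enoate | COc1cc(C2Oc3c(OCc4ccccc4)ccc(/C=C/C(=O)OC)c3C(=O)C2)ccc1OCc1ccccc1
F7 | step 4 | methyl (E)-3-[(2S,4S)-8-(benzyloxy)-2-[4-(benzyloxy)-3-methoxyphenyl]-4-hydroxy-3,4-dihydro-2H-chromen-5-yl]prop-2-enoate | COc1cc([C@H]2Oc3c(OCc4ccccc4)ccc(/C=C/C(=O)OC)c3[C@@H](O)C2)ccc1OCc1ccccc1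
F8 | step 10 | 5,7-bis(benzyloxy)-2-[(2R,3S)-7-(benzyloxy)-2-[4-(benzyloxy)-3-methoxyphenyl]-3-(hydroxymethyl)-2,3-dihydro-1-benzofuran-4-yl]-4H-chromen-4-one | COc1cc([C@@H]2Oc3c(OCc4ccccc4)ccc(-c4cc(=O)c5c(OCc6ccccc6)cc(OCc6ccccc6)cc5o4)c3[C@H]2CO)ccc1OCc1ccccc1
F9 | step 10 | 2,3-epoxide of F8: 4,6-bis(benzyloxy)-1a-[(2R,3S)-7-(benzyloxy)-2-[4-(benzyloxy)-3-methoxyphenyl]-3-(hydroxymethyl)-2,3-dihydro-1-benzofuran-4-yl]-1a,7a-dihydro-7H-oxireno[2,3-b]chromen-7-one (epoxide epimers) | COc1cc([C@@H]2Oc3c(OCc4ccccc4)ccc(C45OC4C(=O)c4c(OCc6ccccc6)cc(OCc6ccccc6)cc4O5)c3[C@H]2CO)ccc1OCc1ccccc1
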